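##Structural features

The target is a spiro[4.5]decane in which a cyclopentane (ring A: C-a bearing the side chain, C-b, C-c, the spiro carbon C-d, the carbinol carbon C-e) shares C-d with a cyclohexane (ring B: C-d, C-f bearing the 3-hydroxypropyl chain, the alkylidene carbon C-g, C-h, C-i, the methyl carbinol carbon C-j). C-a carries a branched (E)-allylic alcohol that runs on into an (E)-alkene, a 1,1-disubstituted alkene and a homoprenyl tail, while C-g carries an exocyclic tetrasubstituted (Z)-2-methyl enal whose formyl group faces C-f. Five stereocentres are contiguous (C-a, C-e, the all-carbon quaternary C-d, C-f and the tertiary carbinol C-j), so C-d is flanked by a stereocentre on three sides. On ring A the C-e hydroxyl is cis to the C-a side chain and trans to C-j, and on ring B the C-j oxygen, the C-f chain and C-e lie on one face. Fragile elements are the conjugated triene (acid, oxidants, light), the enal (geometric lability, a γ-hydrogen at C-f), the tertiary alcohol beside a spiro centre (ionisation with ring expansion) and, at the ketone stage, the C-e/C-d/C-j aldol array (retro-aldol). The real difficulty is the congested C-e–C-d–C-j unit with its quaternary centre, followed by substitution of C-f and not of C-h, which is equally α to C-g. The key step exploits the fact that O–C-j–C-d–C-e is a 1,3-dioxygenated array with oxygen and C-e cis on ring B, exactly what a nitrile oxide leaves when its carbon bonds to C-d and its oxygen to C-j of a C-d=C-j alkene in ring B.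

## Logic of the disconnections

42 from 40. No skeletal bond is cut. The formyl carbon is taken back to a nitrile, and the hydroxyls at C-e, at the chain terminus and on the allylic carbon are taken back to one seven-membered lactone and one pivalate. This keeps every protic or reduction-sensitive group masked until the last operation. The demand is that one hydride reagent carries two esters to alcohols yet stops at the imine stage of the nitrile, and that the enal geometry survives hydrolysis.

40 from 38 and 39. The exocyclic C-g=C bond is cut. The ring B ketone is the natural precursor, and 39 brings the methyl group, the alkene carbon and the masked formyl carbon in one piece. The demand is addition to an α-branched ketone with the nitrile ending syn to C-f.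

38 from 37. The bond between C-f and the first chain carbon is cut. The C-e oxygen is the only anchor from which a three-carbon acceptor reaches C-f but cannot reach C-h; an anchor on the C-j oxygen would reach both α-carbons through rings of equal size. The chain and the C-f stereocentre disappear. The demand is a seven-membered closure by conjugate addition under equilibrating enolisation, on the ring B face that carries C-e.

37 from 36, 36 from 34 and 35, 34 from 33. Only C–O bonds are cut (ketal, the ester that 35 places on O–C-e, the pivalate). The gain is the simple triol 33. The demands are discrimination of primary, secondary and tertiary hydroxyl and a ketal hydrolysis mild enough for the triene.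

33 from 32, 32 from 30, 30 from 22 and 28. After the diol is returned to a cis-fused γ-lactone, the trisubstituted C=C next to C-a is cut. The lactone makes the carbon beside C-a the only acidic site and gives a rigid frame in which elimination favours the E alkene. The whole C11 side chain leaves as 28. The demands are 1,2-addition to a dienal and tolerance of the free tertiary hydroxyl.

28 from 25 and 26, 25 from 23. The sp2–sp2 bond between the methylidene-bearing carbon and the enal β-carbon is cut. Both halves are trivial. The demands are kinetic enol triflate formation and retention of the E geometry.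

22 from 21, 21 from 20, 20 from 18. The lactone C–O bond and the C-e–H bond are undone, then the N–O bond is reconnected. The retro-aldol-prone β-hydroxy ketone is best stored as the heterocycle, and once released its tertiary hydroxyl directs the hydride. 18 has only three stereocentres. The demands are near-neutral N–O cleavage and hydride delivery from the C-j face.

18 from 16 (through 17). C-d–C-e and O–C-j are cut. Two rings and two stereocentres, one of them quaternary, are removed, leaving an achiral cyclohexene with one stereocentre in the tether. The demands are cycloaddition to a tetrasubstituted alkene and facial control from C-a alone.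

16 from 15, 15 from 14, 14 from 13, 13 from 10 and 11. The bond between C-a and the acetate methylene is cut. Auxiliary-controlled alkylation with a reactive electrophile is the safest way to set this centre. The demand is that C-a does not epimerise at the aldehyde stage.

10 from 7 and 8, 7 from 6, 6 from 5, 5 from 1 and 2. The N-acyl bond is cut, ring B is traced back to an arene, and the aryl–CH2 bond is cut. Enolate alkylation followed by a tetrasubstituted enol triflate would leave the alkene position to thermodynamic control. In the arene the positions of alkene and ketal are fixed by the substitution pattern. The demands are the usual Birch regiochemistry and ketalisation without alkene migration.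

## Other disconnections considered

Alternative 1: The cut runs through ring B at C-f–C-g and through the chain between its first and second carbon. Forward, irradiation of the dioxenone photosubstrate A1 (quaternary C-d carrying a vinyl group, silylated C-j carbinol, dioxenone at the end of the two-carbon arm) would give the cyclobutane photoadduct A2 by enone–alkene [2+2] addition. Opening of the dioxinone with retro-aldol cleavage of the cyclobutane would then reveal the C-g ketone and a propanoic acid chain on C-f.
- In its favour: the chain can end only on C-f. On this point it is better than the chosen plan, which needs a tether and a ring closure to exclude C-h. C-g emerges as a free ketone, equal to the chosen plan.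
- Against: A1 must already hold C-d, C-e and C-j in the right configuration, so the key step does not touch the hardest part of the molecule. C-f is set relative to C-d only by the conformation of the forming ring. A2 has nothing on C-a, so the side chain would need later α-functionalisation with renewed control of C-a and C-e. Ultraviolet light excludes any diene-bearing substrate.
- Comparison: both plans store an aldol-type relationship in a ring that is cleaved later, but the chosen plan spends its key step on the quaternary centre and the tertiary carbinol and carries the C-a handle from the start. The alternative would probably be longer.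

Alternative 2: The cuts are C-d–C-f and the ring B bond that becomes the C-h=C-i alkene of the product. Forward, under diarylprolinol silyl ether catalysis, the central carbon of 2-acetylcyclopentanone A3 would add to the β-carbon of the silyloxy enal A4, and the acetyl methyl would condense with the released aldehyde to give the spiro cyclohexenone A5.
- In its favour: it is catalytic and asymmetric, it joins two simple achiral components, and it creates the quaternary C-d and C-f with the chain in place. In catalysis instead of a stoichiometric auxiliary, in convergence, in early step economy and in chain placement it is better than the chosen plan.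
- Against: A5 has carbonyls at C-j and C-e but a methylene at C-g, so oxygen must be brought to C-g later by allylic oxidation with transposition. Methyl addition at C-j must distinguish two ketones and set C-j relative to C-d without an internal control element, whereas the cycloaddition fixes that relationship by mechanism. Diastereocontrol between C-d and C-f with a nearly planar cyclic diketone nucleophile is uncertain. C-a is again unfunctionalised.
- Comparison: the alternative reaches a spiro bicycle faster but with the oxidation pattern of ring B misplaced, so the saving at the start would be repaid by redox and stereochemical corrections later.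

Alternative 3: The cut is C-a–C-b, with ring A seen as a contracted cyclohexane. Forward, methylaluminium bis(4-bromo-2,6-di-tert-butylphenoxide) would open the cis-epoxy silyl ether A6 at the epoxide carbon next to the silyloxy carbon while the ring methylene on the other epoxide carbon migrates anti to the leaving oxygen, giving the β-silyloxy aldehyde A7.
- In its favour: the shift is stereospecific, so the cis relation of C-a and C-e follows from the epoxide geometry. On this point it is equal to or better than the chosen plan, where the same relation rests on a directed reduction. It also delivers a formyl handle on C-a at low temperature.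
- Against: A6 presupposes the whole spiro skeleton with C-d, C-f and C-j already set, so the quaternary centre and tertiary carbinol are not addressed. Hydride shift or migration of the wrong bond can compete. A strong aluminium Lewis acid meets a ketal and a tertiary silyl ether. The formyl carbon still needs several steps to become the branched allylic alcohol carbon, which the lactone aldol–elimination provides in two.
- Comparison: the ring contraction is a good way to finish ring A but not to found the synthesis. The overall route would be longer than the chosen one.

Key step: step 9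

Remark: 1, 2, 8, 11, 23, 26, 35 and 39 are taken as commercial; the configurations of 16, 18 and 42 at C-a, C-d and C-j were checked against each other and needed no correction.

Step 1
Reactants: 1 3-bromo-4-methylanisole; 2 ethyl 4-bromobutanoate
Product: 5 4-(5-methoxy-2-methylphenyl)butanoic acid, via (4-ethoxy-4-oxobutyl)zinc bromide 3 (not isolated), via ethyl 4-(5-methoxy-2-methylphenyl)butanoate 4 (not isolated)
Conditions: 2, Zn, LiCl, THF, 50 °C; then 1, Pd(OAc)2 (2 mol %), SPhos, 60 °C; then LiOH, H2O/MeOH, 50 °C; aq HCl
Reagents that add atoms: lithium hydroxide, [Li+].[OH-]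
Why: Zinc insertion gives an ester-tolerant alkylzinc, Negishi coupling joins it to the ortho-substituted aryl bromide, and saponification in the same flask lets the acid be purified by extraction; the arene pattern (chain ortho to methyl, meta to methoxy) already encodes the later positions of alkene and ketal.

Step 2
Reactants: 5 4-(5-methoxy-2-methylphenyl)butanoic acid
Product: 6 4-(5-methoxy-2-methylcyclohexa-1,4-dien-1-yl)butanoic acid
Conditions: Li, NH3(l), THF, tBuOH, −78 to −33 °C; NH4Cl
Reagents that add atoms: none
Why: Birch reduction of the carboxylate protonates the two unsubstituted ring carbons ortho and meta to methoxy, so the 1,4-diene keeps methoxy on one alkene and both alkyl groups on the other, which fixes the tetrasubstituted C-d=C-j alkene without a regiochemical choice.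

Step 3
Reactants: 6 4-(5-methoxy-2-methylcyclohexa-1,4-dien-1-yl)butanoic acid
Product: 7 4-(8-methyl-1,4-dioxaspiro[4.5]dec-7-en-7-yl)butanoic acid
Conditions: HO(CH2)2OH, PPTS, CH2Cl2, rt
Reagents that add atoms: ethylene glycol, OCCO
Why: Acid-catalysed exchange of the methyl enol ether gives the dioxolane directly; the tetrasubstituted alkene is not conjugated to the enol ether and should stay β,γ to the ketal carbon.

Step 4
Reactants: 7 4-(8-methyl-1,4-dioxaspiro[4.5]dec-7-en-7-yl)butanoic acid; 8 (4R)-4-benzyl-1,3-oxazolidin-2-one
Product: 10 (4R)-4-benzyl-3-[4-(8-methyl-1,4-dioxaspiro[4.5]dec-7-en-7-yl)butanoyl]-1,3-oxazolidin-2-one, via mixed pivalic anhydride 9 (not isolated)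
Conditions: PivCl, Et3N, THF, −20 °C; then 8, LiCl, rt
Reagents that add atoms: none
Why: N-acylation of the oxazolidinone through the mixed anhydride under LiCl/Et3N activation needs no strong base and leaves ketal and alkene untouched.

Step 5
Reactants: 10 (4R)-4-benzyl-3-[4-(8-methyl-1,4-dioxaspiro[4.5]dec-7-en-7-yl)butanoyl]-1,3-oxazolidin-2-one; 11 tert-butyl bromoacetate
Product: 13 tert-butyl (3S)-3-{[(4R)-4-benzyl-2-oxo-1,3-oxazolidin-3-yl]carbonyl}-5-(8-methyl-1,4-dioxaspiro[4.5]dec-7-en-7-yl)pentanoate, via sodium Z-enolate 12 (not isolated)
Conditions: NaN(SiMe3)2, THF, −78 °C; then 11, −78 to −45 °C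
Reagents that add atoms: none
Why: Evans alkylation: the chelated Z-enolate is attacked by the reactive bromoacetate on the face away from the benzyl group, which with the (R)-auxiliary should set C-a as S.

Step 6
Reactants: 13 tert-butyl (3S)-3-{[(4R)-4-benzyl-2-oxo-1,3-oxazolidin-3-yl]carbonyl}-5-(8-methyl-1,4-dioxaspiro[4.5]dec-7-en-7-yl)pentanoate
Product: 14 tert-butyl (3S)-3-(hydroxymethyl)-5-(8-methyl-1,4-dioxaspiro[4.5]dec-7-en-7-yl)pentanoate
Conditions: LiBH4, MeOH (1 equiv), THF, 0 °C
Reagents that add atoms: none
Why: LiBH4 reduces the activated imide carbonyl much faster than the tert-butyl ester and releases the auxiliary; the bulky ester also retards lactonisation of the γ-hydroxy ester.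

Step 7
Reactants: 14 tert-butyl (3S)-3-(hydroxymethyl)-5-(8-methyl-1,4-dioxaspiro[4.5]dec-7-en-7-yl)pentanoate
Product: 15 tert-butyl (3S)-3-formyl-5-(8-methyl-1,4-dioxaspiro[4.5]dec-7-en-7-yl)pentanoate
Conditions: Dess–Martin periodinane, NaHCO3, CH2Cl2, 0 °C to rt
Reagents that add atoms: none
Why: Buffered Dess–Martin oxidation gives the α-branched aldehyde without a base strong enough to epimerise C-a; the aldehyde is used crude.

Step 8
Reactants: 15 tert-butyl (3S)-3-formyl-5-(8-methyl-1,4-dioxaspiro[4.5]dec-7-en-7-yl)pentanoate
Product: 16 tert-butyl (3S)-3-[(E)-(hydroxyimino)methyl]-5-(8-methyl-1,4-dioxaspiro[4.5]dec-7-en-7-yl)pentanoate (the cyclohexenyl aldoxime)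
Conditions: NH2OH·HCl, NaOAc, EtOH/H2O, rt
Reagents that add atoms: hydroxylamine (as hydrochloride), NO
Why: Oxime condensation at pH 5–6 is faster than enolisation, so the C-a configuration should be carried over; oxime geometry does not matter because both isomers give the same nitrile oxide.

Step 9
Reactants: 16 tert-butyl (3S)-3-[(E)-(hydroxyimino)methyl]-5-(8-methyl-1,4-dioxaspiro[4.5]dec-7-en-7-yl)pentanoate
Product: 18 spiro-fused isoxazoline tert-butyl ester (aS,dS,jS), via nitrile oxide 17 (not isolated)
Conditions: aq NaOCl, CH2Cl2, 0 °C to rt, 0.005 M
Reagents that add atoms: none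
Why: Hypochlorite converts the aldoxime (through its hydroximoyl chloride) into nitrile oxide 17, which adds across the C-d=C-j alkene in one concerted, suprafacial [3+2] step (Huisgen cycloaddition). The closest known reaction type is the intramolecular nitrile oxide–alkene cycloaddition of hex-5-enyl nitrile oxides to cyclopenta-fused 2-isoxazolines, here at the demanding end of its scope because the dipolarophile is tetrasubstituted. Ring A closes by C-e–C-d bond formation, a five-membered closure in which the three-carbon tether C-a/C-b/C-c lets the dipole carbon reach only the nearer alkene carbon. The isoxazoline closes in the same transition state by O–C-j bond formation and ends fused to ring A along C-d–C-e and spiro to ring B. C-d and C-j are created together, and their relative configuration (C-e and oxygen cis on ring B) is fixed by the suprafacial mechanism. Their sense relative to C-a is the selectivity the step needs: it is controlled by the C-a stereocentre, whose tert-butyl acetate arm should sit pseudo-equatorial on the convex face of the forming bicycle, cis to C-f and away from C-j. Regiochemistry is secured by the tether (the bridged mode would need a six-membered carbocycle in a strained bicycle), and cycloaddition ahead of furoxan dimerisation by high dilution and the slowly dimerising α-branched dipole. The basic two-phase hypochlorite should leave alkene, ketal and ester alone.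

Step 10
Reactants: 18 spiro-fused isoxazoline tert-butyl ester (aS,dS,jS)
Product: 20 β-hydroxy ketone tert-butyl ester (aS,dR,jS), via β-hydroxy imine 19 (not isolated)
Conditions: Raney Ni, H2 (1 atm), B(OH)3, MeOH/H2O 5:1, rt
Reagents that add atoms: water, O
Why: Hydrogenolysis of the N–O bond gives the β-hydroxy imine, which the boric acid buffer hydrolyses before it can be reduced further; the near-neutral medium avoids retro-aldol cleavage of C-d–C-j, and ketal and ester are inert.

Step 11
Reactants: 20 β-hydroxy ketone tert-butyl ester (aS,dR,jS)
Product: 21 diol tert-butyl ester (aS,dS,eR,jS)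
Conditions: Me4NBH(OAc)3, MeCN/AcOH 1:1, −25 °C
Reagents that add atoms: none
Why: Hydroxyl-directed (Evans–Saksena) reduction: the tertiary C-j hydroxyl exchanges onto boron and delivers hydride to the carbonyl face on which C-j lies, so the new C-e hydroxyl should end trans to C-j and cis to the acetate arm.

Step 12
Reactants: 21 diol tert-butyl ester (aS,dS,eR,jS)
Product: 22 cis-fused γ-lactone (aS,dS,eR,jS)
Conditions: KOtBu (0.2 equiv), THF, 0 °C
Reagents that add atoms: none
Why: The C-e alkoxide closes a five-membered lactone on the cis acetate arm (5-exo-trig acyl substitution) and expels tert-butoxide, which carries the chain; base is chosen over acid so that the tertiary alcohol beside the spiro carbon never meets ionising conditions.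

Step 13
Reactants: 23 6-methylhept-5-en-2-one
Product: 25 6-methylhepta-1,5-dien-2-yl trifluoromethanesulfonate, via potassium enolate 24 (not isolated)
Conditions: KN(SiMe3)2, THF, −78 °C; then PhNTf2, −78 to 0 °C
Reagents that add atoms: N-phenylbis(trifluoromethanesulfonimide), O=S(=O)(N(c1ccccc1)S(=O)(=O)C(F)(F)F)C(F)(F)F
Why: Kinetic deprotonation of the methyl ketone on the methyl side followed by O-sulfonylation gives the 2-substituted vinyl triflate.

Step 14
Reactants: 25 6-methylhepta-1,5-dien-2-yl trifluoromethanesulfonate; 26 2-[(E)-3,3-diethoxyprop-1-enyl]-4,4,5,5-tetramethyl-1,3,2-dioxaborolane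
Product: 28 (2E)-8-methyl-4-methylidenenona-2,7-dienal, via diethyl acetal 27 (not isolated)
Conditions: Pd(PPh3)4 (3 mol %), K3PO4, dioxane/H2O, 50 °C; then 1 M HCl, THF, 0 °C
Reagents that add atoms: water, O
Why: Suzuki–Miyaura coupling of the vinyl triflate with the alkenylboronate keeps the E geometry, and brief mild acid unmasks the aldehyde; the dienal is used fresh.

Step 15
Reactants: 22 cis-fused γ-lactone (aS,dS,eR,jS); 28 (2E)-8-methyl-4-methylidenenona-2,7-dienal
Product: 30 aldol adduct (epimer mixture at the two new centres), via lithium enolate 29 (not isolated)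
Conditions: LiN(iPr)2 (2.3 equiv), THF, −78 °C; then 28, −78 °C; aq NH4Cl
Reagents that add atoms: none
Why: The lactone is the only carbon acid present (the first equivalent of base only deprotonates the tertiary hydroxyl), and its lithium enolate should add 1,2 to the dienal at −78 °C; both new stereocentres are removed in step 16.

Step 16
Reactants: 30 aldol adduct
Product: 32 (E)-alkylidene γ-lactone (aS,dS,eR,jS), via allylic acetate 31 (not isolated)
Conditions: Ac2O, Et3N, DMAP, CH2Cl2, 0 °C; then DBU, rt
Reagents that add atoms: none
Why: Acetylation reaches only the secondary aldol hydroxyl (the C-j hydroxyl is tertiary and hindered), and DBU induces E1cB loss of acetate through the lactone enolate, which should give the more stable E alkylidene lactone with the dienyl chain anti to the carbonyl.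

Step 17
Reactants: 32 (E)-alkylidene γ-lactone (aS,dS,eR,jS)
Product: 33 triol (aS,dS,eR,jS)
Conditions: iBu2AlH (6 equiv), CH2Cl2, −78 to 0 °C; aq potassium sodium tartrate
Reagents that add atoms: none
Why: iBu2AlH reduces the unsaturated lactone by 1,2-addition only, so the alkene geometry is kept while the C-e hydroxyl and the primary allylic alcohol are released together.

Step 18
Reactants: 33 triol (aS,dS,eR,jS)
Product: 34 primary allylic pivalate (aS,dS,eR,jS)
Conditions: PivCl, pyridine, CH2Cl2, 0 °C
Reagents that add atoms: pivaloyl chloride, CC(C)(C)C(=O)Cl
Why: The bulky acyl chloride esterifies the primary allylic alcohol and leaves the neopentyl-type secondary and the tertiary hydroxyl; a pivalate has no α-hydrogen, withstands the later base steps and falls to hydride at the end.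

Step 19
Reactants: 34 primary allylic pivalate (aS,dS,eR,jS); 35 acryloyl chloride
Product: 36 C-e acrylate (aS,dS,eR,jS)
Conditions: 35, iPr2NEt, DMAP (cat.), CH2Cl2, −20 to 0 °C
Reagents that add atoms: none
Why: Acylation of the one remaining secondary hydroxyl; the tertiary C-j hydroxyl should not react under these conditions.

Step 20
Reactants: 36 C-e acrylate (aS,dS,eR,jS)
Product: 37 ring B ketone (aS,dS,eR,jS)
Conditions: PPTS, acetone/H2O 9:1, 45 °C
Reagents that add atoms: water, O
Why: Mild acid hydrolysis of the cyclohexanone dioxolane at a pH that should leave the triene, both esters and the tertiary alcohol intact.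

Step 21
Reactants: 37 ring B ketone (aS,dS,eR,jS)
Product: 38 cis-fused ε-lactone ketone (aS,dS,eR,fS,jS)
Conditions: KOtBu (0.5 equiv), THF/tBuOH, −20 to 0 °C, 0.005 M
Reagents that add atoms: none
Why: Intramolecular Michael addition under equilibrating enolisation: both enolates form, but only the C-f enolate can reach the acrylate, and it must do so by axial attack on the ring B face that carries C-e, giving a cis-fused seven-membered lactone (7-endo-trig) with the chain cis to C-e and to the C-j oxygen; that face is also the one anti to the C-j methyl group.

Step 22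
Reactants: 38 cis-fused ε-lactone ketone (aS,dS,eR,fS,jS); 39 diethyl (1-cyanoethyl)phosphonate
Product: 40 (Z)-unsaturated nitrile (aS,dS,eR,fR,jS)
Conditions: 39, NaH, THF, 0 to 50 °C
Reagents that add atoms: none
Why: Horner–Wadsworth–Emmons olefination with a small, reactive cyano phosphonate anion; the methyl group, the larger substituent on the new alkene carbon, should take the side of the unsubstituted C-h and leave the linear nitrile beside the substituted C-f (Z), while the cis-fused lactone holds the C-f configuration.

Step 23
Reactants: 40 (Z)-unsaturated nitrile (aS,dS,eR,fR,jS)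
Product: 42 28-deacetylbelamcandal, via aldimine 41 (not isolated)
Conditions: iBu2AlH (12 equiv), CH2Cl2, −78 to 0 °C; aq potassium sodium tartrate; then SiO2, wet EtOAc
Reagents that add atoms: water, O
Why: One hydride operation should reduce the lactone to the C-e hydroxyl and the 3-hydroxypropyl chain, cleave the pivalate and stop at the N-aluminio imine of the nitrile, which mild hydrolysis converts into the enal without change of geometry.

Compound list

1 | 3-bromo-4-methylanisole | COc1ccc(C)c(Br)c1 | starting material
2 | ethyl 4-bromobutanoate | CCOC(=O)CCCBr | starting material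
3 | (4-ethoxy-4-oxobutyl)zinc bromide | CCOC(=O)CCC[Zn]Br | intermediate
4 | ethyl 4-(5-methoxy-2-methylphenyl)butanoate | CCOC(=O)CCCc1cc(OC)ccc1C | intermediate
5 | 4-(5-methoxy-2-methylphenyl)butanoic acid | COc1ccc(C)c(CCCC(=O)O)c1 | intermediate
6 | 4-(5-methoxy-2-methylcyclohexa-1,4-dien-1-yl)butanoic acid | COC1=CCC(C)=C(CCCC(=O)O)C1 | intermediate
7 | 4-(8-methyl-1,4-dioxaspiro[4.5]dec-7-en-7-yl)butanoic acid | CC1=C(CCCC(=O)O)CC2(OCCO2)CC1 | intermediate
8 | (4R)-4-benzyl-1,3-oxazolidin-2-one | O=C1N[C@H](Cc2ccccc2)CO1 | starting material
9 | mixed anhydride of 7 with pivalic acid | CC1=C(CCCC(=O)OC(=O)C(C)(C)C)CC2(OCCO2)CC1 | intermediate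
10 | (4R)-4-benzyl-3-[4-(8-methyl-1,4-dioxaspiro[4.5]dec-7-en-7-yl)butanoyl]-1,3-oxazolidin-2-one | CC1=C(CCCC(=O)N3[C@H](Cc4ccccc4)COC3=O)CC2(OCCO2)CC1 | intermediate
11 | tert-butyl bromoacetate | CC(C)(C)OC(=O)CBr | starting material
12 | sodium (Z)-enolate of 10 | [Na+].[O-]/C(=C\CCC1=C(C)CCC2(OCCO2)C1)N3[C@H](Cc4ccccc4)COC3=O | intermediate
13 | tert-butyl (3S)-3-{[(4R)-4-benzyl-2-oxo-1,3-oxazolidin-3-yl]carbonyl}-5-(8-methyl-1,4-dioxaspiro[4.5]dec-7-en-7-yl)pentanoate | CC1=C(CC[C@@H](CC(=O)OC(C)(C)C)C(=O)N3[C@H](Cc4ccccc4)COC3=O)CC2(OCCO2)CC1 | intermediate
14 | tert-butyl (3S)-3-(hydroxymethyl)-5-(8-methyl-1,4-dioxaspiro[4.5]dec-7-en-7-yl)pentanoate | CC1=C(CC[C@@H](CC(=O)OC(C)(C)C)CO)CC2(OCCO2)CC1 | intermediate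
15 | tert-butyl (3S)-3-formyl-5-(8-methyl-1,4-dioxaspiro[4.5]dec-7-en-7-yl)pentanoate | CC1=C(CC[C@@H](CC(=O)OC(C)(C)C)C=O)CC2(OCCO2)CC1 | intermediate
16 | tert-butyl (3S)-3-[(E)-(hydroxyimino)methyl]-5-(8-methyl-1,4-dioxaspiro[4.5]dec-7-en-7-yl)pentanoate | CC1=C(CC[C@@H](CC(=O)OC(C)(C)C)/C=N/O)CC2(OCCO2)CC1 | intermediate
17 | (2S)-2-(2-tert-butoxy-2-oxoethyl)-4-(8-methyl-1,4-dioxaspiro[4.5]dec-7-en-7-yl)butanenitrile oxide | CC1=C(CC[C@@H](CC(=O)OC(C)(C)C)C#[N+][O-])CC2(OCCO2)CC1 | intermediate
18 | spiro-fused isoxazoline (aS,dS,jS): 2-isoxazoline C-e=N–O–C-j fused to ring A along C-d–C-e and spiro at C-d to ring B, dioxolane at C-g, CH2CO2tBu on C-a trans to C-j | O=C(OC(C)(C)C)C[C@@H]1CC[C@@]23CC4(OCCO4)CC[C@]2(C)ON=C13 | intermediate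
19 | β-hydroxy imine: 18 with the N–O bond cleaved (C-e=NH, C-j–OH) | O=C(OC(C)(C)C)C[C@@H]1CC[C@]2(CC3(OCCO3)CC[C@]2(C)O)C1=N | intermediate
20 | β-hydroxy ketone (aS,dR,jS): ring A ketone at C-e, tertiary hydroxyl at C-j cis to C-e on ring B, dioxolane at C-g, CH2CO2tBu on C-a | O=C(OC(C)(C)C)C[C@@H]1CC[C@]2(CC3(OCCO3)CC[C@]2(C)O)C1=O | intermediate
21 | diol (aS,dS,eR,jS): C-e hydroxyl cis to the acetate arm and trans to C-j on ring A | O=C(OC(C)(C)C)C[C@@H]1CC[C@]2(CC3(OCCO3)CC[C@]2(C)O)[C@@H]1O | intermediate
22 | cis-fused γ-lactone (aS,dS,eR,jS): O–C-e acylated by the C-a acetate arm, free C-j hydroxyl, dioxolane at C-g | O=C1C[C@@H]2CC[C@]3(CC4(OCCO4)CC[C@]3(C)O)[C@@H]2O1 | intermediate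
23 | 6-methylhept-5-en-2-one | CC(=O)CCC=C(C)C | starting material
24 | potassium 6-methylhepta-1,5-dien-2-olate | [K+].[O-]C(=C)CCC=C(C)C | intermediate
25 | 6-methylhepta-1,5-dien-2-yl trifluoromethanesulfonate | C=C(OS(=O)(=O)C(F)(F)F)CCC=C(C)C | intermediate
26 | 2-[(E)-3,3-diethoxyprop-1-enyl]-4,4,5,5-tetramethyl-1,3,2-dioxaborolane | CCOC(OCC)/C=C/B1OC(C)(C)C(C)(C)O1 | starting material
27 | (2E)-1,1-diethoxy-8-methyl-4-methylidenenona-2,7-diene | C=C(/C=C/C(OCC)OCC)CCC=C(C)C | intermediate
28 | (2E)-8-methyl-4-methylidenenona-2,7-dienal | C=C(/C=C/C=O)CCC=C(C)C | intermediate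
29 | dilithium salt of 22 (lactone enolate and C-j alkoxide) | [Li+].[Li+].[O-]C1=C[C@@H]2CC[C@]3(CC4(OCCO4)CC[C@]3(C)[O-])[C@@H]2O1 | intermediate
30 | aldol adduct: 22 carrying a (2E)-1-hydroxy-8-methyl-4-methylidenenona-2,7-dienyl group on the lactone α-carbon (epimer mixture at the two new centres) | C=C(/C=C/C(O)C(C(=O)O3)[C@@H]1CC[C@]2(CC4(OCCO4)CC[C@]2(C)O)[C@@H]13)CCC=C(C)C | intermediate
31 | O-acetate of 30 | C=C(/C=C/C(OC(C)=O)C(C(=O)O3)[C@@H]1CC[C@]2(CC4(OCCO4)CC[C@]2(C)O)[C@@H]13)CCC=C(C)C | intermediate
32 | (E)-alkylidene lactone (aS,dS,eR,jS): lactone α-carbon doubly bonded to C-1 of a (2E)-8-methyl-4-methylidenenona-2,7-dien-1-ylidene chain, chain anti to the lactone carbonyl | C=C(/C=C/C=C(/C(=O)O3)[C@@H]1CC[C@]2(CC4(OCCO4)CC[C@]2(C)O)[C@@H]13)CCC=C(C)C | intermediate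
33 | triol (aS,dS,eR,jS): C-a bears the (2E,4E)-1-hydroxy-10-methyl-6-methylideneundeca-2,4,9-trien-2-yl chain, free hydroxyls at C-e and C-j, dioxolane at C-g | C=C(/C=C/C=C(/CO)[C@@H]1CC[C@]2(CC3(OCCO3)CC[C@]2(C)O)[C@@H]1O)CCC=C(C)C | intermediate
34 | pivalate of the primary allylic alcohol of 33 | C=C(/C=C/C=C(/COC(=O)C(C)(C)C)[C@@H]1CC[C@]2(CC3(OCCO3)CC[C@]2(C)O)[C@@H]1O)CCC=C(C)C | intermediate
35 | acryloyl chloride | C=CC(=O)Cl | starting material
36 | 34 acylated on the C-e oxygen as the acrylate | C=C(/C=C/C=C(/COC(=O)C(C)(C)C)[C@@H]1CC[C@]2(CC3(OCCO3)CC[C@]2(C)O)[C@@H]1OC(=O)C=C)CCC=C(C)C | intermediate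
37 | ring B ketone (C-g=O) from 36 | C=C(/C=C/C=C(/COC(=O)C(C)(C)C)[C@@H]1CC[C@]2(CC(=O)CC[C@]2(C)O)[C@@H]1OC(=O)C=C)CCC=C(C)C | intermediate
38 | ε-lactone ketone (aS,dS,eR,fS,jS): C-f linked through CH2CH2C(=O) to the C-e oxygen, chain cis to C-e and to the C-j oxygen on ring B, ketone at C-g | C=C(/C=C/C=C(/COC(=O)C(C)(C)C)[C@@H]1CC[C@]2([C@H](CCC(=O)O3)C(=O)CC[C@]2(C)O)[C@@H]13)CCC=C(C)C | intermediate
39 | diethyl (1-cyanoethyl)phosphonate | CCOP(=O)(OCC)C(C)C#N | starting material
40 | (2Z)-2-(ring B C-g-ylidene)propanenitrile (aS,dS,eR,fR,jS): nitrile syn to C-f, ε-lactone and pivalate retained | C=C(/C=C/C=C(/COC(=O)C(C)(C)C)[C@@H]1CC[C@]2([C@H](CCC(=O)O3)/C(=C(/C)C#N)CC[C@]2(C)O)[C@@H]13)CCC=C(C)C | intermediate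
41 | aldimine corresponding to 42 (CH=NH in place of CHO) | C=C(/C=C/C=C(/CO)[C@@H]1CC[C@]2([C@H](CCCO)/C(=C(/C)C=N)CC[C@]2(C)O)[C@@H]1O)CCC=C(C)C | intermediate
42 | 28-deacetylbelamcandal (aS,dS,eR,fR,jS; side-chain alkenes E,E; enal Z) | C=C(/C=C/C=C(/CO)[C@@H]1CC[C@]2([C@H](CCCO)/C(=C(/C)C=O)CC[C@]2(C)O)[C@@H]1O)CCC=C(C)C | target

Total step count: 23. Longest linear sequence: 21 steps (steps 1–12 and 15–23); steps 13 and 14 make fragment 28.

Least certain steps

Step 9 (key step). The cycloaddition onto a tetrasubstituted alkene may be slow enough for dimerisation of the dipole to compete. Facial discrimination by the single C-a centre may be incomplete. Electrophilic chlorination of the electron-rich alkene could set in if the aqueous phase loses its basicity. Any diastereomer from attack on the other face must be removed at the stage of 18, because later equilibration at C-a would carry it into the enantiomeric series. Fallback: generate the same dipole by dehydration instead of oxidation. Starting from 14, iodination (I2, PPh3, imidazole) would give the primary iodide F1, nitrite displacement (NaNO2, DMSO) the nitroalkane F2, and slow dehydration with PhNCO/Et3N in benzene at 60–80 °C would form 17 without oxidant at a temperature at which the hindered alkene can react, returning to the route at 18.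

Step 21. Closure of the seven-membered ring may be slow, so that intermolecular conjugate addition, reaction through the unproductive C-h enolate, or reversal of the addition competes. Fallback: change the nucleophile from an enolate to an enamine. Starting from 37, pyrrolidine with catalytic AcOH and molecular sieves would form both enamines reversibly; only the C-f enamine F3 can reach the acrylate (intramolecular Stork enamine Michael addition under neutral conditions), and aqueous hydrolysis returns to the route at 38.

Step 22. Addition to the α-branched ketone may be outrun by enolisation, and geometric control in forming the tetrasubstituted alkene may be poor because methyl and nitrile differ only modestly in size. Acyl migration of the lactone to the C-j oxygen under base would be harmless, since both lactones give the same triol in step 23. Fallback: change the olefination manifold. Starting from 38, lithiated 2-(trimethylsilyl)propanenitrile should add irreversibly at −78 °C to give the β-silyl alkoxide F4, which loses silanolate on warming (Peterson olefination) and returns to the route at 40, where geometric isomers can be separated while they are still configurationally stable.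

Step 23. Reduction of the hindered pivalate and of the lactone may be incomplete at temperatures at which the aluminated imine is safe, or warming may bring over-reduction of the imine. Fallback: divide the hydride work by chemoselectivity. Starting from 40, LiBH4 in THF/MeOH should reduce lactone and pivalate but not the conjugated nitrile, giving the tetraol nitrile F5; iBu2AlH at −78 °C followed by mild hydrolysis then acts on the nitrile alone and returns to the route at 42.

Step 16. Geometric control in the elimination may be lost, or the acetate may ionise towards the dienyl system and not leave by the E1cB path. Fallback: replace aldol–elimination by a Wittig olefination. Starting from 22, bromination of the dianion (LiN(SiMe3)2, then BrCCl2CCl2Br) would give the α-bromo lactone F6, PPh3 followed by Et3N the stabilised phosphorane F7, and reaction of F7 with 28 should give the E alkylidene lactone directly, returning to the route at 32.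

Further compounds

F1 | step 9 | tert-butyl (3S)-3-(iodomethyl)-5-(8-methyl-1,4-dioxaspiro[4.5]dec-7-en-7-yl)pentanoate | CC1=C(CC[C@@H](CC(=O)OC(C)(C)C)CI)CC2(OCCO2)CC1
F2 | step 9 | tert-butyl (3S)-5-(8-methyl-1,4-dioxaspiro[4.5]dec-7-en-7-yl)-3-(nitromethyl)pentanoate | CC1=C(CC[C@@H](CC(=O)OC(C)(C)C)C[N+](=O)[O-])CC2(OCCO2)CC1
F3 | step 21 | pyrrolidine enamine of 37 with the C-f=C-g double bond | C=C(/C=C/C=C(/COC(=O)C(C)(C)C)[C@@H]1CC[C@]2(C=C(N3CCCC3)CC[C@]2(C)O)[C@@H]1OC(=O)C=C)CCC=C(C)C
F4 | step 22 | dilithium β-silyl alkoxide from addition of lithiated 2-(trimethylsilyl)propanenitrile to C-g of 38 (epimer mixture at the two new centres) | C=C(/C=C/C=C(/COC(=O)C(C)(C)C)[C@@H]1CC[C@]2([C@H](CCC(=O)O3)C([O-])(C(C)(C#N)[Si](C)(C)C)CC[C@]2(C)[O-])[C@@H]13)CCC=C(C)C.[Li+].[Li+]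
F5 | step 23 | tetraol nitrile: 42 with C≡N in place of CHO | C=C(/C=C/C=C(/CO)[C@@H]1CC[C@]2([C@H](CCCO)/C(=C(/C)C#N)CC[C@]2(C)O)[C@@H]1O)CCC=C(C)C
F6 | step 16 | α-bromo derivative of lactone 22 (epimer mixture at the brominated carbon) | O=C1C(Br)[C@@H]2CC[C@]3(CC4(OCCO4)CC[C@]3(C)O)[C@@H]2O1
F7 | step 16 | α-(triphenylphosphoranylidene) derivative of lactone 22 | O=C1C(=P(c5ccccc5)(c6ccccc6)c7ccccc7)[C@@H]2CC[C@]3(CC4(OCCO4)CC[C@]3(C)O)[C@@H]2O1
A1 | alternative 1 | dioxenone photosubstrate: cyclopentanol with quaternary C-d bearing vinyl and the silylated C-j carbinol arm ending in a 2,2-dimethyl-1,3-dioxin-4-one | C1CC[C@@](C=C)([C@@](C)(O[Si](C)(C)C)CCC2=CC(=O)OC(C)(C)O2)[C@@H]1O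
A2 | alternative 1 | cyclobutane photoadduct | C1CC[C@]2([C@@H]3C[C@H]4C(=O)OC(C)(C)O[C@@]34CC[C@]2(C)O[Si](C)(C)C)[C@@H]1O
A3 | alternative 2 | 2-acetylcyclopentanone | CC(=O)C1CCCC1=O
A4 | alternative 2 | (2E)-6-(tert-butyldimethylsilyloxy)hex-2-enal | O=C/C=C/CCCO[Si](C)(C)C(C)(C)C
A5 | alternative 2 | spiro cyclohexenone diketone | C1CC[C@]2([C@H](CCCO[Si](C)(C)C(C)(C)C)CC=CC2=O)C1=O
A6 | alternative 3 | cis-epoxy triethylsilyl ether of the spiro[5.5] precursor | O1[C@@H]2CC[C@]3([C@H](CCCO[Si](C)(C)C(C)(C)C)C4(OCCO4)CC[C@]3(C)O[Si](C)(C)C)[C@H](O[Si](CC)(CC)CC)[C@H]12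
A7 | alternative 3 | ring A β-silyloxy aldehyde | O=C[C@@H]1CC[C@]2([C@H](CCCO[Si](C)(C)C(C)(C)C)C3(OCCO3)CC[C@]2(C)O[Si](C)(C)C)[C@@H]1O[Si](CC)(CC)CC
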